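**Retrosynthetic overview**

- The route rests on ring A (C4a, C5, C6, C7, C8, C8a). Its oxygens O5 and O7 are meta to each other, O5 must stay a free phenol beside C4=O and O7 must carry the sulfate. A vinylketene plus siloxyalkyne benzannulation delivers this pattern with O5 free and O7 as a silyl ether.
- Key disconnection: ring A is cut at C8a–C8, C7–C8, C5–C6 and C4a–C5. This gives a 2-aryl-3-benzyloxy-4-pyranone with a diazoacetyl group on C8a, and the alkyne i-Pr3SiO–C≡C–SiMe3.
- Ring C is kojic acid. Ring B is attached by Suzuki–Miyaura coupling at the brominated carbon next to the ring oxygen (flavone C2). The CH2OH group is taken through the acid and acid chloride to the diazo ketone.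
- Order of rings: ring C (bought), ring B (coupled), ring A (built last). The end game is C6 protodesilylation, O7 desilylation, 7-O-sulfation and hydrogenolysis of both benzyl ethers.

Key step: step 8

Assumption: the target is taken as the free hydrogen sulfate drawn in the SMILES; the sulfate is carried as its sodium salt and the acid form is liberated only in the last operation. Flavone numbering (O1, C2–C4, C4a, C5–C8, C8a) is used for ring atoms in the discussion, also for the pyranone precursors.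

**Route**

Step 1
Reactants: 1 kojic acid [5-hydroxy-2-(hydroxymethyl)-4H-pyran-4-one]
Product: 2 6-bromo-5-hydroxy-2-(hydroxymethyl)-4H-pyran-4-one
Conditions: NBS (1.05 equiv), MeCN, 0 °C → rt
Reagents that add atoms: N-bromosuccinimide, O=C1CCC(=O)N1Br
Why: Electrophilic bromination of the 3-hydroxy-4-pyranone enol occurs at its only free ortho carbon (C6, next to the ring oxygen), the known site of halogenation of kojic acid.

Step 2
Reactants: 2 6-bromo-5-hydroxy-2-(hydroxymethyl)-4H-pyran-4-one
Product: 3 5-(benzyloxy)-6-bromo-2-(hydroxymethyl)-4H-pyran-4-one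
Conditions: BnBr (1.1 equiv), K2CO3, DMF, rt
Reagents that add atoms: benzyl bromide, BrCc1ccccc1
Why: Williamson etherification; K2CO3 deprotonates only the acidic enolic OH, so the primary alcohol stays free.

Step 3
Reactants: 3 5-(benzyloxy)-6-bromo-2-(hydroxymethyl)-4H-pyran-4-one; 4 4-(benzyloxy)-3-methoxyphenylboronic acid
Product: 5 3-(benzyloxy)-2-[4-(benzyloxy)-3-methoxyphenyl]-6-(hydroxymethyl)-4H-pyran-4-one
Conditions: Pd(PPh3)4 (5 mol %), Na2CO3, 1,4-dioxane/H2O, 85 °C
Reagents that add atoms: none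
Why: Suzuki–Miyaura coupling; the C–Br bond is a vinylogous acyl bromide that adds readily to zerovalent palladium, and the benzyl ether and free alcohol are inert.

Step 4
Reactants: 5 3-(benzyloxy)-2-[4-(benzyloxy)-3-methoxyphenyl]-6-(hydroxymethyl)-4H-pyran-4-one
Product: 7 5-(benzyloxy)-6-[4-(benzyloxy)-3-methoxyphenyl]-4-oxo-4H-pyran-2-carboxylic acid, via pyranone-2-carbaldehyde 6 (not isolated)
Conditions: TEMPO (0.2 equiv), PhI(OAc)2 (2.2 equiv), MeCN/H2O (1:1), rt
Reagents that add atoms: water, O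
Why: Oxoammonium (TEMPO/PhI(OAc)2) oxidation of the primary alcohol to the aldehyde, whose hydrate is oxidised on to the acid; aryl ethers and the pyranone are not touched.

Step 5
Reactants: 7 5-(benzyloxy)-6-[4-(benzyloxy)-3-methoxyphenyl]-4-oxo-4H-pyran-2-carboxylic acid
Product: 8 5-(benzyloxy)-6-[4-(benzyloxy)-3-methoxyphenyl]-4-oxo-4H-pyran-2-carbonyl chloride
Conditions: (COCl)2 (1.3 equiv), DMF (cat.), CH2Cl2, 0 °C → rt; evaporate, use crude
Reagents that add atoms: oxalyl chloride, O=C(Cl)C(=O)Cl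
Why: Acid chloride formation through the Vilsmeier-type chloroiminium species, as practised for 4-oxopyran-2-carboxylic and chromone-2-carboxylic acids.

Step 6
Reactants: 8 5-(benzyloxy)-6-[4-(benzyloxy)-3-methoxyphenyl]-4-oxo-4H-pyran-2-carbonyl chloride
Product: 9 3-(benzyloxy)-2-[4-(benzyloxy)-3-methoxyphenyl]-6-(2-diazoacetyl)-4H-pyran-4-one
Conditions: CH2N2 (3 equiv), Et2O/THF, 0 °C; AcOH quench
Reagents that add atoms: diazomethane, C=[N+]=[N-]
Why: Acylation of diazomethane (first stage of the Arndt–Eistert sequence); the acyl chloride is far more electrophilic than the ring C=C bonds, and the extra diazomethane removes HCl as chloromethane so the diazo ketone is not converted to the chloromethyl ketone.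

Step 7
Reactants: 10 ethynyltrimethylsilane
Product: 13 triisopropyl{[2-(trimethylsilyl)ethynyl]oxy}silane, via lithium (trimethylsilyl)acetylide 11 (not isolated), via lithium silylynolate 12 (not isolated)
Conditions: n-BuLi, THF, −78 °C; t-BuOOLi (from t-BuOOH + LiN(SiMe3)2), −78 → 0 °C; i-Pr3SiOTf, −78 °C → rt
Reagents that add atoms: lithium tert-butyl peroxide (made in the flask from tert-butyl hydroperoxide), [Li+].[O-]OC(C)(C)C; triisopropylsilyl trifluoromethanesulfonate, CC(C)[Si](OS(=O)(=O)C(F)(F)F)(C(C)C)C(C)C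
Why: Oxidation of a lithium acetylide by lithium tert-butyl peroxide (attack on the peroxide oxygen) gives the ynolate, and the bulky triisopropylsilyl triflate should silylate it on oxygen, whereas small silyl groups go to carbon.

Step 8
Reactants: 9 3-(benzyloxy)-2-[4-(benzyloxy)-3-methoxyphenyl]-6-(2-diazoacetyl)-4H-pyran-4-one; 13 triisopropyl{[2-(trimethylsilyl)ethynyl]oxy}silane
Product: 18 3,4'-di-O-benzyl-7-O-(triisopropylsilyl)-6-(trimethylsilyl)isorhamnetin, via pyranonylketene 14 (not isolated), via siloxycyclobutenone 15 (not isolated), via dienylketene 16 (not isolated), via cyclohexadienone 17 (not isolated)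
Conditions: 13 (2 equiv), degassed ClCH2CH2Cl (0.2 M), hν (300 nm, Pyrex), rt until 9 is consumed; then 80 °C in the dark
Reagents that add atoms: none
Why: Proposed new method: light expels N2 from 9 and the Wolff shift moves C8a from the acyl carbon to the former diazo carbon (C8a–C8), giving ketene 14, a vinylketene whose vinyl unit is the C4a=C8a bond of the pyranone; the siloxyalkyne then adds across the ketene C=C bond in a (2+2) cycloaddition with its silicon-bearing carbon (β to oxygen, nucleophilic) on the ketene carbonyl carbon (C5–C6 and C7–C8), giving cyclobutenone 15. Four-electron electrocyclic opening of 15 (light or 80 °C) gives dienylketene 16, and ring A closes by a thermal six-electron disrotatory electrocyclisation that joins the ketene carbon to C4a (C4a–C5); enolisation of the doubly activated C4a–H of dienone 17 gives the phenol. The closest known reaction type is the Danheiser benzannulation of aryl, heteroaryl and vinyl diazo ketones with siloxyalkynes through a photochemical Wolff rearrangement; a 4-pyranone has not served as the vinyl partner. The closure should be favoured here because C4a is the nucleophilic α-carbon of a vinylogous ester and meets an electrophilic ketene carbon, and because the pyranone gives up far less aromatic stabilisation than a benzene ring does in the known cases. No stereocentre is kept: C8 of 15 and C4a of 17 are transient and racemic. The step needs one orientation in the (2+2) addition, which the polarisation of the siloxyalkyne secures so that the silyloxy carbon becomes C7 meta to the new 5-OH, and chemoselective excitation of the diazo ketone, helped by irradiating only until 9 is gone, finishing in the dark, and by the hydrogen-bonded 5-hydroxy-4-ketone unit of the product, which deactivates its excited state by proton transfer.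

Step 9
Reactants: 18 3,4'-di-O-benzyl-7-O-(triisopropylsilyl)-6-(trimethylsilyl)isorhamnetin
Product: 19 3,4'-di-O-benzyl-7-O-(triisopropylsilyl)isorhamnetin
Conditions: CF3CO2H (10 equiv), CH2Cl2, 0 °C → rt
Reagents that add atoms: none
Why: ipso-Protodesilylation by electrophilic aromatic substitution; C6 is ortho to O5 and O7 and para to O1, and the β-silicon effect stabilises the arenium ion, while benzyl ethers tolerate dilute acid (any loss of the 7-O-silyl group is harmless, since step 10 removes it).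

Step 10
Reactants: 19 3,4'-di-O-benzyl-7-O-(triisopropylsilyl)isorhamnetin
Product: 20 3,4'-di-O-benzylisorhamnetin [3-(benzyloxy)-2-[4-(benzyloxy)-3-methoxyphenyl]-5,7-dihydroxy-4H-chromen-4-one]
Conditions: Bu4NF (1.2 equiv), AcOH (1.5 equiv), THF, 0 °C
Reagents that add atoms: none
Why: Fluoride cleavage of the aryl silyl ether, driven by the Si–F bond; acetic acid buffers the phenoxide so the flavonol is not exposed to strong base.

Step 11
Reactants: 20 3,4'-di-O-benzylisorhamnetin
Product: 22 sodium salt of the 3,4'-di-O-benzyl derivative of the target, via pyridinium sulfate 21 (not isolated)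
Conditions: SO3·pyridine (3 equiv), pyridine, rt → 40 °C; aq. NaHCO3; C18 chromatography
Reagents that add atoms: sulfur trioxide pyridine complex, [O-]S(=O)(=O)[n+]1ccccc1; sodium hydrogen carbonate, [Na+].OC([O-])=O
Why: O-Sulfonation of a phenol by an amine–SO3 complex; only the acidic, unhindered 7-OH reacts, because the 5-OH is locked in a hydrogen bond to C4=O and the 3- and 4'-oxygens are benzylated.

Step 12
Reactants: 22 sodium salt of the 3,4'-di-O-benzyl derivative of the target
Product: 24 target, via the target's sodium salt 23 (not isolated)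
Conditions: H2 (1 atm), 10% Pd/C, MeOH/THF, rt; then HCl (1.0 equiv, 0.1 M), 0 °C, C18 desalting, freeze-drying
Reagents that add atoms: none
Why: Hydrogenolysis of both benzyl ethers; the aryl sulfate monoester anion and the flavonol C2=C3 bond are not reduced at 1 atm, and one equivalent of cold acid gives the hydrogen sulfate without solvolysis of the S–O bond.

**Compound list**

1 | kojic acid | O=c1cc(CO)occ1O | starting material
2 | 6-bromo-5-hydroxy-2-(hydroxymethyl)-4H-pyran-4-one | O=c1cc(CO)oc(Br)c1O | intermediate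
3 | 5-(benzyloxy)-6-bromo-2-(hydroxymethyl)-4H-pyran-4-one | O=c1cc(CO)oc(Br)c1OCc1ccccc1 | intermediate
4 | 4-(benzyloxy)-3-methoxyphenylboronic acid | COc1cc(B(O)O)ccc1OCc1ccccc1 | starting material
5 | 3-(benzyloxy)-2-[4-(benzyloxy)-3-methoxyphenyl]-6-(hydroxymethyl)-4H-pyran-4-one | COc1cc(-c2oc(CO)cc(=O)c2OCc2ccccc2)ccc1OCc1ccccc1 | intermediate
6 | 5-(benzyloxy)-6-[4-(benzyloxy)-3-methoxyphenyl]-4-oxo-4H-pyran-2-carbaldehyde (not isolated) | COc1cc(-c2oc(C=O)cc(=O)c2OCc2ccccc2)ccc1OCc1ccccc1 | intermediate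
7 | 5-(benzyloxy)-6-[4-(benzyloxy)-3-methoxyphenyl]-4-oxo-4H-pyran-2-carboxylic acid | COc1cc(-c2oc(C(=O)O)cc(=O)c2OCc2ccccc2)ccc1OCc1ccccc1 | intermediate
8 | 5-(benzyloxy)-6-[4-(benzyloxy)-3-methoxyphenyl]-4-oxo-4H-pyran-2-carbonyl chloride | COc1cc(-c2oc(C(=O)Cl)cc(=O)c2OCc2ccccc2)ccc1OCc1ccccc1 | intermediate
9 | 3-(benzyloxy)-2-[4-(benzyloxy)-3-methoxyphenyl]-6-(2-diazoacetyl)-4H-pyran-4-one | COc1cc(-c2oc(C(=O)C=[N+]=[N-])cc(=O)c2OCc2ccccc2)ccc1OCc1ccccc1 | intermediate
10 | ethynyltrimethylsilane | C#C[Si](C)(C)C | starting material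
11 | lithium (trimethylsilyl)acetylide (not isolated) | [Li+].[C-]#C[Si](C)(C)C | intermediate
12 | lithium 2-(trimethylsilyl)ethynolate (not isolated) | [Li+].[O-]C#C[Si](C)(C)C | intermediate
13 | triisopropyl{[2-(trimethylsilyl)ethynyl]oxy}silane | CC(C)[Si](OC#C[Si](C)(C)C)(C(C)C)C(C)C | intermediate
14 | 3-(benzyloxy)-2-[4-(benzyloxy)-3-methoxyphenyl]-6-(2-oxoethenyl)-4H-pyran-4-one (ketene, not isolated) | COc1cc(-c2oc(C=C=O)cc(=O)c2OCc2ccccc2)ccc1OCc1ccccc1 | intermediate
15 | 4-{5-(benzyloxy)-6-[4-(benzyloxy)-3-methoxyphenyl]-4-oxo-4H-pyran-2-yl}-3-(triisopropylsilyloxy)-2-(trimethylsilyl)cyclobut-2-en-1-one (racemic, not isolated) | COc1cc(-c2oc(C3C(=O)C([Si](C)(C)C)=C3O[Si](C(C)C)(C(C)C)C(C)C)cc(=O)c2OCc2ccccc2)ccc1OCc1ccccc1 | intermediate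
16 | dienylketene: 4-(pyranon-2-yl)-3-(triisopropylsilyloxy)-2-(trimethylsilyl)buta-1,3-dien-1-one, pyranonyl group cis to the ketene carbon chain across C7=C8 (E by the sequence rule, not isolated) | COc1cc(-c2oc(/C=C(\C(=C=O)[Si](C)(C)C)O[Si](C(C)C)(C(C)C)C(C)C)cc(=O)c2OCc2ccccc2)ccc1OCc1ccccc1 | intermediate
17 | 4a-H keto tautomer of 18: 3-(benzyloxy)-2-[4-(benzyloxy)-3-methoxyphenyl]-7-(triisopropylsilyloxy)-6-(trimethylsilyl)-4aH-chromene-4,5-dione (racemic, not isolated) | COc1cc(C2=C(OCc3ccccc3)C(=O)C3C(=O)C([Si](C)(C)C)=C(O[Si](C(C)C)(C(C)C)C(C)C)C=C3O2)ccc1OCc1ccccc1 | intermediate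
18 | 3,4'-di-O-benzyl-7-O-(triisopropylsilyl)-6-(trimethylsilyl)isorhamnetin | COc1cc(-c2oc3cc(O[Si](C(C)C)(C(C)C)C(C)C)c([Si](C)(C)C)c(O)c3c(=O)c2OCc2ccccc2)ccc1OCc1ccccc1 | intermediate
19 | 3,4'-di-O-benzyl-7-O-(triisopropylsilyl)isorhamnetin | COc1cc(-c2oc3cc(O[Si](C(C)C)(C(C)C)C(C)C)cc(O)c3c(=O)c2OCc2ccccc2)ccc1OCc1ccccc1 | intermediate
20 | 3,4'-di-O-benzylisorhamnetin | COc1cc(-c2oc3cc(O)cc(O)c3c(=O)c2OCc2ccccc2)ccc1OCc1ccccc1 | intermediate
21 | pyridinium salt of the 3,4'-di-O-benzyl derivative of the target (not isolated) | COc1cc(-c2oc3cc(OS(=O)(=O)[O-])cc(O)c3c(=O)c2OCc2ccccc2)ccc1OCc1ccccc1.c1cc[nH+]cc1 | intermediate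
22 | sodium salt of the 3,4'-di-O-benzyl derivative of the target | COc1cc(-c2oc3cc(OS(=O)(=O)[O-])cc(O)c3c(=O)c2OCc2ccccc2)ccc1OCc1ccccc1.[Na+] | intermediate
23 | sodium salt of the target (not isolated) | COc1cc(-c2oc3cc(OS(=O)(=O)[O-])cc(O)c3c(=O)c2O)ccc1O.[Na+] | intermediate
24 | target | COc1cc(-c2oc3cc(OS(=O)(=O)O)cc(O)c3c(=O)c2O)ccc1O | target

**Step count and risks**

Total step count: 12. Longest linear sequence: 11 steps (steps 1 to 6 and 8 to 12); step 7 supplies the alkyne.

Steps most likely to fail: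

1. Step 8 (Proposed new method). Three processes may defeat it. The excited 3-benzyloxy-2-aryl-4-pyranone chromophore may react on its own, by hydrogen abstraction from the OCH2Ph group by the excited C4 carbonyl or by rearrangement of the pyranone ring. The ketene may be consumed by moisture or by dimerisation faster than the alkyne traps it. The ring opening of the cyclobutenone may turn the pyranonyl group outward, so that closure onto C4a stalls.
   Fallback (known chemistry; ring A is bought instead of built): it sets out from boronic acid 4 and returns at 20. Commercial 5,7-dihydroxy-4H-chromen-4-one is protected (MOMCl, NaH, DMF) as 5,7-bis(methoxymethoxy)-4H-chromen-4-one F1. Conjugate addition of 4 to F1 under divalent palladium catalysis (Pd(OCOCF3)2, 2,2'-bipyridine, NH4PF6, H2O, ClCH2CH2Cl, 60 °C) should give racemic 2-[4-(benzyloxy)-3-methoxyphenyl]-5,7-bis(methoxymethoxy)chroman-4-one F2. DDQ (1,4-dioxane, reflux) should dehydrogenate it to 2-[4-(benzyloxy)-3-methoxyphenyl]-5,7-bis(methoxymethoxy)-4H-chromen-4-one F3. Epoxidation of the C2=C3 bond with dimethyldioxirane (acetone/CH2Cl2, 0 °C) and opening of the epoxide on silica should give 2-[4-(benzyloxy)-3-methoxyphenyl]-3-hydroxy-5,7-bis(methoxymethoxy)-4H-chromen-4-one F4. Benzylation (BnBr, K2CO3, DMF) gives 3-(benzyloxy)-2-[4-(benzyloxy)-3-methoxyphenyl]-5,7-bis(methoxymethoxy)-4H-chromen-4-one F5, and HCl in MeOH/THF removes both methoxymethyl groups to give 20.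

2. Step 7. The ambident ynolate may be silylated at carbon instead of oxygen, giving a bis-silylketene, or tert-butoxide may cleave the C–Si bond of the acetylide or ynolate.
   Fallback (an alkyl ynol ether in place of the silyl ynol ether): it sets out from diazo ketone 9 and returns at 20. tert-Butoxyethyne F6, made from (Z)-1-bromo-2-tert-butoxyethene with NaNH2 in liquid NH3, replaces 13 under the conditions of step 8. After ketene 14 the cascade should run through 4-{5-(benzyloxy)-6-[4-(benzyloxy)-3-methoxyphenyl]-4-oxo-4H-pyran-2-yl}-3-tert-butoxycyclobut-2-en-1-one F7, the dienylketene 3-tert-butoxy-4-(pyranon-2-yl)buta-1,3-dien-1-one F8 and the 4a-H keto tautomer 3-(benzyloxy)-2-[4-(benzyloxy)-3-methoxyphenyl]-7-tert-butoxy-4aH-chromene-4,5-dione F9 to 3,4'-di-O-benzyl-7-O-tert-butylisorhamnetin F10. CF3CO2H in CH2Cl2 then cleaves the tert-butyl ether and gives 20 directly, with no silyl group on C6 to remove.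

3. Step 6. Diazomethane may add as a 1,3-dipole across the electron-poor C=C bonds of the pyranone, or HCl may convert the diazo ketone to the chloromethyl ketone.
   Fallback (diazo transfer to a methyl ketone instead of acylation of diazomethane): it sets out from acid chloride 8 and returns at 9. MeNHOMe·HCl and pyridine in CH2Cl2 give 5-(benzyloxy)-6-[4-(benzyloxy)-3-methoxyphenyl]-N-methoxy-N-methyl-4-oxo-4H-pyran-2-carboxamide F11. MeMgBr (THF, −78 °C) gives 6-acetyl-3-(benzyloxy)-2-[4-(benzyloxy)-3-methoxyphenyl]-4H-pyran-4-one F12. LiN(SiMe3)2 and CF3CO2CH2CF3 (THF, −78 °C) give 1-{5-(benzyloxy)-6-[4-(benzyloxy)-3-methoxyphenyl]-4-oxo-4H-pyran-2-yl}-4,4,4-trifluorobutane-1,3-dione F13, which is not isolated. Detrifluoroacetylative diazo transfer with MsN3, Et3N and H2O in MeCN then gives 9.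

**Further compounds**

F1 | step 8 | 5,7-bis(methoxymethoxy)-4H-chromen-4-one | COCOc1cc(OCOC)c2c(=O)ccoc2c1
F2 | step 8 | 2-[4-(benzyloxy)-3-methoxyphenyl]-5,7-bis(methoxymethoxy)chroman-4-one (racemic) | COCOc1cc(OCOC)c2c(c1)OC(c1ccc(OCc3ccccc3)c(OC)c1)CC2=O
F3 | step 8 | 2-[4-(benzyloxy)-3-methoxyphenyl]-5,7-bis(methoxymethoxy)-4H-chromen-4-one | COCOc1cc(OCOC)c2c(=O)cc(-c3ccc(OCc4ccccc4)c(OC)c3)oc2c1
F4 | step 8 | 2-[4-(benzyloxy)-3-methoxyphenyl]-3-hydroxy-5,7-bis(methoxymethoxy)-4H-chromen-4-one | COCOc1cc(OCOC)c2c(=O)c(O)c(-c3ccc(OCc4ccccc4)c(OC)c3)oc2c1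
F5 | step 8 | 3-(benzyloxy)-2-[4-(benzyloxy)-3-methoxyphenyl]-5,7-bis(methoxymethoxy)-4H-chromen-4-one | COCOc1cc(OCOC)c2c(=O)c(OCc3ccccc3)c(-c3ccc(OCc4ccccc4)c(OC)c3)oc2c1
F6 | step 7 | tert-butoxyethyne | C#COC(C)(C)C
F7 | step 7 | 4-{5-(benzyloxy)-6-[4-(benzyloxy)-3-methoxyphenyl]-4-oxo-4H-pyran-2-yl}-3-tert-butoxycyclobut-2-en-1-one (racemic) | COc1cc(-c2oc(C3C(=O)C=C3OC(C)(C)C)cc(=O)c2OCc2ccccc2)ccc1OCc1ccccc1
F8 | step 7 | 3-tert-butoxy-4-(pyranon-2-yl)buta-1,3-dien-1-one (dienylketene, pyranonyl cis to the ketene chain) | COc1cc(-c2oc(/C=C(\C=C=O)OC(C)(C)C)cc(=O)c2OCc2ccccc2)ccc1OCc1ccccc1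
F9 | step 7 | 3-(benzyloxy)-2-[4-(benzyloxy)-3-methoxyphenyl]-7-tert-butoxy-4aH-chromene-4,5-dione (racemic) | COc1cc(C2=C(OCc3ccccc3)C(=O)C3C(=O)C=C(OC(C)(C)C)C=C3O2)ccc1OCc1ccccc1
F10 | step 7 | 3,4'-di-O-benzyl-7-O-tert-butylisorhamnetin | COc1cc(-c2oc3cc(OC(C)(C)C)cc(O)c3c(=O)c2OCc2ccccc2)ccc1OCc1ccccc1
F11 | step 6 | 5-(benzyloxy)-6-[4-(benzyloxy)-3-methoxyphenyl]-N-methoxy-N-methyl-4-oxo-4H-pyran-2-carboxamide | COc1cc(-c2oc(C(=O)N(C)OC)cc(=O)c2OCc2ccccc2)ccc1OCc1ccccc1
F12 | step 6 | 6-acetyl-3-(benzyloxy)-2-[4-(benzyloxy)-3-methoxyphenyl]-4H-pyran-4-one | COc1cc(-c2oc(C(C)=O)cc(=O)c2OCc2ccccc2)ccc1OCc1ccccc1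
F13 | step 6 | 1-{5-(benzyloxy)-6-[4-(benzyloxy)-3-methoxyphenyl]-4-oxo-4H-pyran-2-yl}-4,4,4-trifluorobutane-1,3-dione | COc1cc(-c2oc(C(=O)CC(=O)C(F)(F)F)cc(=O)c2OCc2ccccc2)ccc1OCc1ccccc1
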